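**Plan**
- **Cuts:** the phenol protecting groups and the 3-O-acetyl group come off last, and C4=O is traced back to a C4 carbinol. Ring C is then cut at C3–C4 and at O1–C2, and the 7-O–prenyl bond is cut back to prenyl bromide.
- **Enabling feature:** in ring C the chain O1–C8a–C4a–C4 is the phenol oxygen, two arene carbons and the formyl carbon of a ring-A salicylaldehyde. C2–C3, with ring B on C2 and oxygen on C3, is the C=C of the enol acetate of a catechol-type arylacetaldehyde.
- **Forward order:** rings A and B are bought. Ring A receives the prenyl ether and one silyl ether (steps 1–2). Ring B is silylated and extended by Wittig olefination and Baeyer–Villiger oxidation to the pure E enol acetate (steps 3–5). Ring C, the only ring made, closes in step 6, and oxidation, deacetylation and desilylation follow (steps 7–9).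
- **Stereochemistry:** C3 comes from the chiral counter-anion of a confined Brønsted acid during C3–C4 bond formation. C2 is relayed from C3 by anti closure on an acetate-bridged cation (2,3-trans). The C4 carbinol centre disappears on oxidation.
- **Protecting groups:** aryl TBS ethers tolerate the anhydrous acid of step 6 and leave with fluoride. The acid-labile aryl prenyl ether and the base-labile dihydroflavonol therefore never meet strong acid or base.

Key step: step 6

Abbreviations: TBS = tert-butyldimethylsilyl; prenyl = 3-methylbut-2-en-1-yl.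

Assumption: the sense of induction of the confined acid cannot be derived from a model, so the route is drawn for the catalyst antipode that gives the (2R,3S) flavan series, to be fixed by correlating the final product with the (2R,3R) dihydroflavonol series.

Step 1
Reactants: 1 2,4,6-trihydroxybenzaldehyde; 2 prenyl bromide (1-bromo-3-methylbut-2-ene)
Product: 3 2,6-dihydroxy-4-(prenyloxy)benzaldehyde
Conditions: K2CO3 (1.0 equiv), acetone, rt
Reagents that add atoms: none
Why: Williamson ether synthesis: the 4-OH is the most acidic hydroxyl and the only one that cannot hydrogen-bond to the formyl oxygen, so one equivalent of weak base in an aprotic solvent should place the prenyl group on O4 rather than on O2/O6 or on a ring carbon.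

Step 2
Reactants: 3 2,6-dihydroxy-4-(prenyloxy)benzaldehyde
Product: 4 2-(TBS-oxy)-6-hydroxy-4-(prenyloxy)benzaldehyde
Conditions: TBSCl (1.05 equiv), imidazole, CH2Cl2, 0 °C
Reagents that add atoms: TBSCl, CC(C)(C)[Si](C)(C)Cl
Why: Imidazole-promoted silylation of a phenol: the two hydroxyls are equivalent by symmetry, and once one is silylated the other is held in the hydrogen bond to the formyl oxygen, which should stop the reaction at the mono-ether.

Step 3
Reactants: 5 3,4-dihydroxybenzaldehyde
Product: 6 3,4-bis(TBS-oxy)benzaldehyde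
Conditions: TBSCl (2.4 equiv), imidazole, DMF, rt
Reagents that add atoms: TBSCl, CC(C)(C)[Si](C)(C)Cl
Why: Standard imidazole-promoted silylation of both catechol hydroxyls, which leaves the aldehyde untouched and gives a well-known building block.

Step 4
Reactants: 6 3,4-bis(TBS-oxy)benzaldehyde; 7 1-(triphenylphosphoranylidene)propan-2-one
Product: 8 (E)-4-[3,4-bis(TBS-oxy)phenyl]but-3-en-2-one
Conditions: toluene, 80 °C
Reagents that add atoms: none
Why: Wittig olefination with a stabilised acyl ylide, which runs without added base (no risk to the base-labile aryl silyl ethers) and gives the E enone.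

Step 5
Reactants: 8 (E)-4-[3,4-bis(TBS-oxy)phenyl]but-3-en-2-one
Product: 9 (E)-2-[3,4-bis(TBS-oxy)phenyl]ethenyl acetate
Conditions: Oxone, dry DMF, rt
Reagents that add atoms: potassium peroxymonosulfate (active component of Oxone), [K+].[O-]S(=O)(=O)OO
Why: Baeyer–Villiger oxidation of an α,β-unsaturated methyl ketone, known for benzylideneacetones: the alkenyl group migrates in preference to methyl with retention of the double-bond geometry, so the E enol acetate should form free of its Z isomer.

Step 6
Reactants: 4 2-(TBS-oxy)-6-hydroxy-4-(prenyloxy)benzaldehyde; 9 (E)-2-[3,4-bis(TBS-oxy)phenyl]ethenyl acetate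
Product: 11 (2R,3S,4R)-5,3',4'-tris(TBS-oxy)-7-(prenyloxy)flavan-3,4-diol 3-acetate, via acyloxonium ion 10 (not isolated)
Conditions: chiral IDPi acid (BINOL-derived N-triflyl imidodiphosphorimidate, 5 mol %), 5 Å MS, CHCl3, −40 °C, slow addition of 9
Reagents that add atoms: none
Why: Proposed new method: the confined acid protonates the chelated formyl group of 4 to a hydroxy-substituted ortho-quinone methide cation, the acetoxy-bearing carbon of 9 adds to its C4 terminus (Prins-type C3–C4 bond formation) because the charge then develops on the carbon that carries the para-silyloxyaryl ring, and the acetate carbonyl folds onto that carbon to give the trans-disubstituted dioxolanylium ion 10. The closest known reaction types are confined-acid Prins cyclisations and intramolecular [4+2] reactions of salicylaldehyde-derived ortho-quinone methides, acid-catalysed annulations of such species with styrenes to 4-oxygenated flavans, and chiral phosphoric acid [4+2] reactions of ortho-quinone methides with vinyl arenes, whereas an enol ester as the 2π partner in an intermolecular enantioselective reaction of a free salicylaldehyde is without precedent. Ring C closes when the phenol oxygen opens 10 at C2 from the face opposite the acyloxy bridge (6-exo-tet at the dioxolanylium carbon, overall a formal inverse-demand [4+2]) and returns the proton to the catalyst anion. C3 is set in the C–C bond-forming event by the chiral counter-anion, which must tell apart the two faces of the geometrically pure E alkene; C2 follows from C3 through the anti opening of 10 and is backed by the diequatorial preference of the 2-aryl and 3-acyloxy groups; C4 depends on the formyl face attacked, is expected trans to C3 and is erased in step 7. Regioselectivity rests on the far better cation stabilisation by the 4-silyloxyaryl group than by the weakly donating acetoxy group, chemoselectivity over the prenyl alkene rests on its inductive deactivation by the allylic aryloxy group and on its geometric inability to reach C4 of its own molecule, and aryl silyl ethers are used because they resist anhydrous acid where acetal-type groups would ionise.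

Step 7
Reactants: 11 (2R,3S,4R)-5,3',4'-tris(TBS-oxy)-7-(prenyloxy)flavan-3,4-diol 3-acetate
Product: 12 (2R,3R)-3-acetoxy-5,3',4'-tris(TBS-oxy)-7-(prenyloxy)flavan-4-one
Conditions: DMP, pyridine, CH2Cl2, 0 °C → rt
Reagents that add atoms: none
Why: Dess–Martin oxidation of a secondary benzylic alcohol under buffered conditions, precedented for protected flavan-3,4-diol derivatives: either C4 epimer converges on the same ketone, every phenol is masked, the prenyl alkene is inert, and C2 and C3 are not touched (the C3 descriptor changes from S to R only through the priority rules).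

Step 8
Reactants: 12 (2R,3R)-3-acetoxy-5,3',4'-tris(TBS-oxy)-7-(prenyloxy)flavan-4-one
Product: 13 (2R,3R)-3-hydroxy-5,3',4'-tris(TBS-oxy)-7-(prenyloxy)flavan-4-one
Conditions: [tBu2Sn(OH)Cl]2 (5 mol %), MeOH/THF, 40 °C
Reagents that add atoms: none
Why: Neutral organotin-catalysed transesterification (methanolysis of an acetate), a known mild deacetylation that favours esters next to a coordinating carbonyl group, avoids both the base that would enolise C3 and open ring C by β-elimination of O1 and the mineral acid that would ionise the aryl prenyl ether.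

Step 9
Reactants: 13 (2R,3R)-3-hydroxy-5,3',4'-tris(TBS-oxy)-7-(prenyloxy)flavan-4-one
Product: 14 (2R,3R)-2-(3,4-dihydroxyphenyl)-3,5-dihydroxy-7-(prenyloxy)chroman-4-one (7-O-prenyltaxifolin)
Conditions: KHF2, MeOH, rt, Ar
Reagents that add atoms: none
Why: Fluoride cleavage of phenolic silyl ethers with potassium hydrogen difluoride, a known method that runs at slightly acidic pH, should free the 5-OH and the catechol without affecting the prenyl ether or the two stereocentres next to the ketone.

**Compound list**
1 | 2,4,6-trihydroxybenzaldehyde | O=Cc1c(O)cc(O)cc1O | starting material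
2 | prenyl bromide | CC(C)=CCBr | starting material
3 | 2,6-dihydroxy-4-(prenyloxy)benzaldehyde | CC(C)=CCOc1cc(O)c(C=O)c(O)c1 | intermediate
4 | 2-(TBS-oxy)-6-hydroxy-4-(prenyloxy)benzaldehyde | CC(C)=CCOc1cc(O)c(C=O)c(O[Si](C)(C)C(C)(C)C)c1 | intermediate
5 | 3,4-dihydroxybenzaldehyde | O=Cc1ccc(O)c(O)c1 | starting material
6 | 3,4-bis(TBS-oxy)benzaldehyde | O=Cc1ccc(O[Si](C)(C)C(C)(C)C)c(O[Si](C)(C)C(C)(C)C)c1 | intermediate
7 | 1-(triphenylphosphoranylidene)propan-2-one | CC(=O)C=P(c1ccccc1)(c1ccccc1)c1ccccc1 | starting material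
8 | (E)-4-[3,4-bis(TBS-oxy)phenyl]but-3-en-2-one | CC(=O)/C=C/c1ccc(O[Si](C)(C)C(C)(C)C)c(O[Si](C)(C)C(C)(C)C)c1 | intermediate
9 | (E)-2-[3,4-bis(TBS-oxy)phenyl]ethenyl acetate | CC(=O)O/C=C/c1ccc(O[Si](C)(C)C(C)(C)C)c(O[Si](C)(C)C(C)(C)C)c1 | intermediate
10 | trans-4,5-disubstituted 2-methyl-1,3-dioxolan-2-ylium (acyloxonium) ion bridging C2 and C3, ring C still open, 2S,3S,4R in flavan numbering, ion pair with the catalyst anion | CC1=[O+][C@@H](c2ccc(O[Si](C)(C)C(C)(C)C)c(O[Si](C)(C)C(C)(C)C)c2)[C@@H](O1)[C@H](O)c1c(O)cc(OCC=C(C)C)cc1O[Si](C)(C)C(C)(C)C | intermediate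
11 | (2R,3S,4R)-5,3',4'-tris(TBS-oxy)-7-(prenyloxy)flavan-3,4-diol 3-acetate (2,3-trans-3,4-trans; the C4 configuration is of no consequence) | CC(C)=CCOc1cc(O[Si](C)(C)C(C)(C)C)c2c(c1)O[C@H](c1ccc(O[Si](C)(C)C(C)(C)C)c(O[Si](C)(C)C(C)(C)C)c1)[C@@H](OC(C)=O)[C@@H]2O | intermediate
12 | (2R,3R)-3-acetoxy-5,3',4'-tris(TBS-oxy)-7-(prenyloxy)flavan-4-one | CC(C)=CCOc1cc(O[Si](C)(C)C(C)(C)C)c2c(c1)O[C@H](c1ccc(O[Si](C)(C)C(C)(C)C)c(O[Si](C)(C)C(C)(C)C)c1)[C@@H](OC(C)=O)C2=O | intermediate
13 | (2R,3R)-3-hydroxy-5,3',4'-tris(TBS-oxy)-7-(prenyloxy)flavan-4-one | CC(C)=CCOc1cc(O[Si](C)(C)C(C)(C)C)c2c(c1)O[C@H](c1ccc(O[Si](C)(C)C(C)(C)C)c(O[Si](C)(C)C(C)(C)C)c1)[C@@H](O)C2=O | intermediate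
14 | (2R,3R)-2-(3,4-dihydroxyphenyl)-3,5-dihydroxy-7-(prenyloxy)chroman-4-one | CC(C)=CCOc1cc(O)c2c(c1)O[C@H](c1ccc(O)c(O)c1)[C@@H](O)C2=O | target

**Step count**
Total step count: 9. Longest linear sequence: 7 (steps 3, 4, 5, 6, 7, 8, 9).

**Steps most likely to fail**

**Step 6.**
- **What may go wrong:** the strongly donor-stabilised formyl cation may react too slowly with a weakly nucleophilic alkene. The acid may ionise the newly formed C4 carbinol or oligomerise the alkene. Facial selectivity at C3 may be poor.
- **Fallback (known chemistry):** a chalcone epoxide route that sets out from 2 and 6 and comes back at 14.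
- **Ring A ketone:** commercial 2,4,6-trihydroxyacetophenone is O-prenylated with 2 (K2CO3, acetone) to 1-[2,6-dihydroxy-4-(prenyloxy)phenyl]ethanone F1. This is silylated on both phenols (TBSCl, imidazole, DMAP, DMF, 50 °C) to 1-[2,6-bis(TBS-oxy)-4-(prenyloxy)phenyl]ethanone F2.
- **Chalcone:** the lithium enolate of F2 (LiHMDS, THF, −78 °C) adds to 6 to give the racemic β-hydroxy ketone F3. Dehydration through its mesylate (MsCl, Et3N) gives the (E)-chalcone F4.
- **Epoxidation:** amine-catalysed Weitz–Scheffer epoxidation (α,α-diarylprolinol, TBHP, hexane) attacks only the electron-poor enone and leaves the prenyl alkene alone. It should give the (αR,βS)-chalcone epoxide F5.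
- **Ring closure:** KHF2 in MeOH then frees the phenols. One of the two equivalent ortho phenols opens the epoxide at the benzylic carbon (6-endo-tet, inversion, C3 retained) and gives 14 directly.

**Step 8.**
- **What may go wrong:** transesterification at the hindered C3 ester may be slow. Under forcing conditions C3 may enolise, ring C may open, and the C2/C3 integrity would be lost.
- **Fallback:** the ester is removed before the ketone exists. It sets out from 11 and comes back at 13, and replaces steps 7 and 8.
- **Sequence:** DIBAL-H (CH2Cl2, −78 °C) cleaves the acetate reductively without harming the aryl silyl ethers and gives (2R,3S,4R)-5,3',4'-tris(TBS-oxy)-7-(prenyloxy)flavan-3,4-diol F6. Activated MnO2 (CH2Cl2, rt) then oxidises the electron-rich benzylic C4 carbinol in preference to the aliphatic C3 carbinol.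

**Step 5.**
- **What may go wrong:** the electron-rich enol acetate may be over-oxidised. The hydrogen sulfate in the reagent may strip aryl silyl groups.
- **Fallback:** enolisation and acylation in place of oxygen insertion. It sets out from 6 and comes back at 9.
- **Sequence:** Wittig methoxymethylenation (Ph3PCH2OMe Cl, NaHMDS, THF, 0 °C) gives 1,2-bis(TBS-oxy)-4-(2-methoxyethenyl)benzene F7 as an E/Z mixture. Mild hydrolysis (aq. HCl, THF, rt) gives [3,4-bis(TBS-oxy)phenyl]acetaldehyde F8.
- **Acylation:** O-acetylation of the enolate of F8 (Ac2O, Et3N, DMAP, CH2Cl2) gives 9 together with (Z)-2-[3,4-bis(TBS-oxy)phenyl]ethenyl acetate F9, which is removed by chromatography.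

**Further compounds**
F1 | step 6 | 1-[2,6-dihydroxy-4-(prenyloxy)phenyl]ethanone | CC(C)=CCOc1cc(O)c(C(C)=O)c(O)c1
F2 | step 6 | 1-[2,6-bis(TBS-oxy)-4-(prenyloxy)phenyl]ethanone | CC(C)=CCOc1cc(O[Si](C)(C)C(C)(C)C)c(C(C)=O)c(O[Si](C)(C)C(C)(C)C)c1
F3 | step 6 | racemic 1-[2,6-bis(TBS-oxy)-4-(prenyloxy)phenyl]-3-[3,4-bis(TBS-oxy)phenyl]-3-hydroxypropan-1-one | CC(C)=CCOc1cc(O[Si](C)(C)C(C)(C)C)c(C(=O)CC(O)c2ccc(O[Si](C)(C)C(C)(C)C)c(O[Si](C)(C)C(C)(C)C)c2)c(O[Si](C)(C)C(C)(C)C)c1
F4 | step 6 | (E)-1-[2,6-bis(TBS-oxy)-4-(prenyloxy)phenyl]-3-[3,4-bis(TBS-oxy)phenyl]prop-2-en-1-one | CC(C)=CCOc1cc(O[Si](C)(C)C(C)(C)C)c(C(=O)/C=C/c2ccc(O[Si](C)(C)C(C)(C)C)c(O[Si](C)(C)C(C)(C)C)c2)c(O[Si](C)(C)C(C)(C)C)c1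
F5 | step 6 | [2,6-bis(TBS-oxy)-4-(prenyloxy)phenyl] {(2R,3S)-3-[3,4-bis(TBS-oxy)phenyl]oxiran-2-yl} ketone (trans, αR,βS) | CC(C)=CCOc1cc(O[Si](C)(C)C(C)(C)C)c(C(=O)[C@@H]2O[C@H]2c2ccc(O[Si](C)(C)C(C)(C)C)c(O[Si](C)(C)C(C)(C)C)c2)c(O[Si](C)(C)C(C)(C)C)c1
F6 | step 8 | (2R,3S,4R)-5,3',4'-tris(TBS-oxy)-7-(prenyloxy)flavan-3,4-diol | CC(C)=CCOc1cc(O[Si](C)(C)C(C)(C)C)c2c(c1)O[C@H](c1ccc(O[Si](C)(C)C(C)(C)C)c(O[Si](C)(C)C(C)(C)C)c1)[C@@H](O)[C@@H]2O
F7 | step 5 | 1,2-bis(TBS-oxy)-4-(2-methoxyethenyl)benzene (E/Z mixture) | COC=Cc1ccc(O[Si](C)(C)C(C)(C)C)c(O[Si](C)(C)C(C)(C)C)c1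
F8 | step 5 | [3,4-bis(TBS-oxy)phenyl]acetaldehyde | O=CCc1ccc(O[Si](C)(C)C(C)(C)C)c(O[Si](C)(C)C(C)(C)C)c1
F9 | step 5 | (Z)-2-[3,4-bis(TBS-oxy)phenyl]ethenyl acetate | CC(=O)O/C=C\c1ccc(O[Si](C)(C)C(C)(C)C)c(O[Si](C)(C)C(C)(C)C)c1
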